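Remark on the chemistry: locants follow hydronaphthalene numbering of the acid part (C1 carboxyl-bearing, C2 methyl-bearing, C4a and C8a ring fusion, C5 side-chain-bearing; ring A = C1–C4/C4a/C8a, ring B = C4a/C5–C8/C8a). The given SMILES corresponds to (1S,2R,4aR,8aR) in the acid part and (2S) in the glycerol unit. Both enantiomers of 3-bromo-2-methylpropan-1-ol and of glycidol are taken as commercial.

## The problem

The acid part of 28 is a cis-fused 1,2,3,4,4a,7,8,8a-octahydronaphthalene with four contiguous stereocentres: C2 (methyl), C1 (carboxyl), C8a (methyl) and C4a (methyl). C8a and C4a are adjacent quaternary ring-fusion carbons with their methyl groups on the same face. Making the C4a–C8a bond between two fully substituted carbons, in one absolute sense, is the hardest part, because neither carbon can be corrected afterwards. Ring B holds a trisubstituted C5=C6 double bond whose C5 is bonded to quaternary C4a and carries the 4-methylpent-3-enyl chain, so this alkene must be placed regiospecifically and, like the side-chain alkene, kept away from strong acid and unselective oxidants or boranes. C2 is the only stereocentre that can be bought; it can control C4a and C8a if it already sits on the chain that closes ring A. C1 is α to the carboxyl group and is required equatorial, trans to the C2 methyl, so it can be left to thermodynamic control. The glycerol stereocentre is too remote to be influenced by the decalin and must come from an enantiopure three-carbon unit; the carboxyl carbon is neopentyl-like and hard to acylate with, and the 1,3-diacylglycerol with its free 2-hydroxyl is prone to acyl migration. The enabling feature is ring B itself: it is a cyclohexene whose C5=C6 bond lies where a [4+2] cycloaddition leaves it if C4a=C5–C6=C7 is the diene and C8=C8a the dienophile, and C1, attached directly to C8a, can be a ketone carbonyl that activates this dienophile from inside the four-carbon tether C1–C4 that becomes ring A.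

## Retrosynthesis

**Glycerol ester.** In 28 the bond between the carboxyl oxygen and the glycerol CH2 is cut, not the acyl C–O bond. This gives acid 25 and (R)-glycidyl acetate 27, which is one step from (S)-glycidol 26. Acylating a protected glycerol would require attack at a carbonyl flanked by a quaternary and a tertiary carbon, and would need protection, deprotection and selective acetylation of a migration-prone diol. Opening the epoxide makes the ester at oxygen, brings the acetate and the stereocentre, and reveals the 2-hydroxyl in the same step. The forward reaction must open the epoxide at its terminal carbon and must not be basic.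

**Carboxyl carbon.** The exocyclic C1–CO2H bond is cut: 25 comes from aldehyde 24, 24 from alcohol 22, 22 from the 1-methylidene compound 20, and 20 from ketone 19. This costs four steps, but it leaves C1 as a carbonyl, which the key step needs. It also lets C1 be set last by equilibration of the aldehyde, where the required configuration is the equatorial one. The forward steps must methylenate a hindered ketone without epimerising C2 and hydroborate one of three alkenes.

**Key disconnection.** In 19 the ring-B bonds C7–C8 and C4a–C8a are cut in the retro-[4+2] sense. Both rings open and acyclic trienone 18 results, with a single stereocentre (the future C2). Cutting ring A instead (Alternative 2) would make the bond between the two quaternary carbons the leading bond of the cycloaddition and would leave the C5=C6 alkene and the side chain to be installed later. The chosen cut forms the C7–C8 bond between two CH2 termini first, delivers C5=C6 with the chain already on C5, and turns one stereocentre into three. The forward reaction must give the endo (cis-fused) mode and a single diene face.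

**Trienone.** In 18 the C1–C8a bond is cut to give aldehyde 15 and isopropenylmagnesium bromide 16, which supplies C8, C8a and the C8a methyl. Aldehyde 15 comes from alcohol 14 and silyl ether 13. The vinyl group of 13 (C6=C7) comes from the ester carbon of 10 through allylic alcohol 11 and enal 12 by Wittig methylenation. The forward steps must not epimerise the α-methyl centre and must keep the tetrasubstituted alkene geometry.

**Tetrasubstituted alkene.** The C4a=C5 double bond of 10 must carry the tether trans to the ester carbon, so that the tether is on the outside of the diene. The C4a–CH3 bond is cut: 10 comes from (Z)-enol triflate 9 by stereoretentive methyl coupling, and 9 from β-keto ester 7, whose sodium chelate fixes the geometry. Ester 7 is assembled from methyl acetoacetate 3 by γ-alkylation with bromide 2 (C3–C4 bond, giving 5) and α-alkylation with 5-bromo-2-methylpent-2-ene 6 (bond from C5 to the side chain). Bromide 2 is the silyl ether of (S)-3-bromo-2-methylpropan-1-ol 1, which provides C1–C3 and the C2 stereocentre.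

## Roads not taken

Alternative 1: Intermolecular Diels–Alder on a preformed ring B, the most obvious plan. The cut is at C1–C8a and C4–C4a. 2,3-Dimethylcyclohex-2-en-1-one A1 would react with methyl (2E)-3-methylpenta-2,4-dienoate A2 to give the cis-fused keto ester A3, followed by hydrogenation of C2=C3 and an enol triflate/cross-coupling sequence at C5. The chosen plan is better for four reasons:
- A1 is a tetrasubstituted enone and A2 an electron-poor diene, so the cycloaddition is both sterically and electronically mismatched.
- C2 would have to be set afterwards by face-selective hydrogenation with nothing to direct it.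
- A3 would be racemic unless a chiral catalyst could activate a tetrasubstituted enone.
- The ring-B alkene and side chain would cost further steps, whereas the chosen plan makes the same C4a–C8a bond intramolecularly, after an unhindered first bond, with C2 in place and the alkene and chain arriving in the cycloaddition.

Alternative 2: The reverse intramolecular Diels–Alder, with ring A as the cycloadduct. The cut is at C1–C2 and C4a–C8a. Methyl (2E,8E,10E)-3,8-dimethyl-7-oxododeca-2,8,10-trienoate A4 would cyclise to keto ester A5 and create all four ring stereocentres at once. It is weaker on four counts: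
- The dienophile is a β,β-disubstituted enoate and the diene is conjugated to a ketone, so both partners are electron-poor.
- In the polarised transition state the leading bond runs from the enoate β-carbon (C8a) to C4a, which is the bond between the two fully substituted carbons.
- The target needs the ester-exo, cis-fused mode, which Lewis acids disfavour.
- A4 has no stereocentre, so absolute control would need an auxiliary, and A5 would still need hydrogenation of C3=C4 and triflation/coupling at C5.

Alternative 3: Intramolecular Michael addition followed by angular methylation. The cut is at C1–C8a and C4a–CH3. In methyl (3R)-3-methyl-5-(2-methyl-6-oxocyclohex-1-en-1-yl)pentanoate A6 the ester α-carbon would add to the enone β-carbon, and the ring-fusion enolate would be methylated to give keto ester A7. It is weaker on three counts: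
- The ester α-protons of A6 are less acidic than the γ-protons of its enone, so the required enolate would not form selectively, and addition to a fully substituted β-carbon is reversible.
- Nothing reliable controls the face of methylation at C4a, that is, cis versus trans fusion.
- A7 would still need the C5 triflation/coupling steps.

Key step: step 13

## Route

Step 1
Reactants: 1 (S)-3-bromo-2-methylpropan-1-ol
Product: 2 (S)-(3-bromo-2-methylpropoxy)(tert-butyl)dimethylsilane
Conditions: TBSCl, imidazole, CH2Cl2, 0 °C → rt
Reagents that add atoms: tert-butyldimethylsilyl chloride, CC(C)(C)[Si](C)(C)Cl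
Why: Standard silylation of the primary alcohol; the stereocentre is not involved, and the silyl ether should survive the enolate alkylations, the organomagnesium coupling and the hydride reduction that follow.

Step 2
Reactants: 2 (S)-(3-bromo-2-methylpropoxy)(tert-butyl)dimethylsilane; 3 methyl acetoacetate
Product: 5 methyl (6R)-7-[(tert-butyldimethylsilyl)oxy]-6-methyl-3-oxoheptanoate, via methyl acetoacetate dianion 4 (not isolated)
Conditions: 3 (excess), NaH, THF, 0 °C; n-BuLi, 0 °C; then 2, 0 °C → rt; AcOH
Reagents that add atoms: none
Why: Acetoacetate dianion alkylation: the more basic terminal carbanion displaces the primary bromide (SN2) and forms the future C3–C4 bond; the stereocentre is untouched.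

Step 3
Reactants: 5 methyl (6R)-7-[(tert-butyldimethylsilyl)oxy]-6-methyl-3-oxoheptanoate; 6 5-bromo-2-methylpent-2-ene
Product: 7 methyl (6R)-7-[(tert-butyldimethylsilyl)oxy]-6-methyl-2-(4-methylpent-3-en-1-yl)-3-oxoheptanoate (C2 epimers)
Conditions: K2CO3, DMF, 50 °C
Reagents that add atoms: none
Why: C-alkylation of the doubly activated α-carbon of the β-keto ester with the primary homoallylic bromide installs the chain that will sit on C5; the new α-centre is removed in step 4.

Step 4
Reactants: 7 methyl (6R)-7-[(tert-butyldimethylsilyl)oxy]-6-methyl-2-(4-methylpent-3-en-1-yl)-3-oxoheptanoate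
Product: 9 methyl (2Z,6R)-7-[(tert-butyldimethylsilyl)oxy]-6-methyl-2-(4-methylpent-3-en-1-yl)-3-{[(trifluoromethyl)sulfonyl]oxy}hept-2-enoate, via sodium Z-enolate chelate 8 (not isolated)
Conditions: NaH, Et2O, 0 °C; then Tf2O, −78 → 0 °C
Reagents that add atoms: trifluoromethanesulfonic anhydride, O=S(=O)(OS(=O)(=O)C(F)(F)F)C(F)(F)F
Why: The sodium cation holds the enolate oxygen and the ester carbonyl on the same side, and O-sulfonylation should trap this geometry as the (Z)-enol triflate (chelation-controlled enol triflation of 2-alkyl-3-oxo esters); any minor (E)-isomer is removed by chromatography here or at 10.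

Step 5
Reactants: 9 methyl (2Z,6R)-7-[(tert-butyldimethylsilyl)oxy]-6-methyl-2-(4-methylpent-3-en-1-yl)-3-{[(trifluoromethyl)sulfonyl]oxy}hept-2-enoate
Product: 10 methyl (2E,6R)-7-[(tert-butyldimethylsilyl)oxy]-3,6-dimethyl-2-(4-methylpent-3-en-1-yl)hept-2-enoate
Conditions: MeMgBr, Fe(acac)3 (5 mol %), THF/NMP, −30 °C
Reagents that add atoms: methylmagnesium bromide, C[Mg]Br
Why: Iron-catalysed Kumada-type coupling of enol triflates with MeMgBr proceeds with retention of alkene geometry and outruns addition to the ester, so the future C4a methyl ends cis to the ester carbon and the tether trans to it.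

Step 6
Reactants: 10 methyl (2E,6R)-7-[(tert-butyldimethylsilyl)oxy]-3,6-dimethyl-2-(4-methylpent-3-en-1-yl)hept-2-enoate
Product: 11 (2E,6R)-7-[(tert-butyldimethylsilyl)oxy]-3,6-dimethyl-2-(4-methylpent-3-en-1-yl)hept-2-en-1-ol
Conditions: i-Bu2AlH, CH2Cl2, −78 → 0 °C
Reagents that add atoms: none
Why: 1,2-Reduction of the conjugated ester to the allylic alcohol; silyl ether and alkenes are inert.

Step 7
Reactants: 11 (2E,6R)-7-[(tert-butyldimethylsilyl)oxy]-3,6-dimethyl-2-(4-methylpent-3-en-1-yl)hept-2-en-1-ol
Product: 12 (2E,6R)-7-[(tert-butyldimethylsilyl)oxy]-3,6-dimethyl-2-(4-methylpent-3-en-1-yl)hept-2-enal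
Conditions: MnO2, CH2Cl2, rt
Reagents that add atoms: none
Why: MnO2 oxidises only the allylic alcohol and is neutral, so the tetrasubstituted double bond should keep its geometry.

Step 8
Reactants: 12 (2E,6R)-7-[(tert-butyldimethylsilyl)oxy]-3,6-dimethyl-2-(4-methylpent-3-en-1-yl)hept-2-enal
Product: 13 tert-butyl{[(2R,5E)-2,5-dimethyl-6-(4-methylpent-3-en-1-yl)octa-5,7-dien-1-yl]oxy}dimethylsilane
Conditions: Ph3PCH3Br, KOt-Bu, THF, 0 °C; then 12, −78 → 0 °C
Reagents that add atoms: methyltriphenylphosphonium bromide, C[P+](c1ccccc1)(c1ccccc1)c1ccccc1.[Br-]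
Why: Wittig methylenation of the aldehyde supplies C7 and completes the 1,3-diene, with the tether on the outside (E) position of the substituted diene terminus; low temperature limits γ-deprotonation of the enal.

Step 9
Reactants: 13 tert-butyl{[(2R,5E)-2,5-dimethyl-6-(4-methylpent-3-en-1-yl)octa-5,7-dien-1-yl]oxy}dimethylsilane
Product: 14 (2R,5E)-2,5-dimethyl-6-(4-methylpent-3-en-1-yl)octa-5,7-dien-1-ol
Conditions: Bu4NF, THF, 0 °C → rt
Reagents that add atoms: none
Why: Fluoride cleavage of the primary silyl ether; no acid touches the diene.

Step 10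
Reactants: 14 (2R,5E)-2,5-dimethyl-6-(4-methylpent-3-en-1-yl)octa-5,7-dien-1-ol
Product: 15 (2R,5E)-2,5-dimethyl-6-(4-methylpent-3-en-1-yl)octa-5,7-dienal
Conditions: Dess–Martin periodinane, pyridine, CH2Cl2, 0 °C
Reagents that add atoms: none
Why: Buffered Dess–Martin oxidation should give the α-methyl aldehyde without epimerisation; it is used at once.

Step 11
Reactants: 15 (2R,5E)-2,5-dimethyl-6-(4-methylpent-3-en-1-yl)octa-5,7-dienal; 16 isopropenylmagnesium bromide
Product: 17 (4R,7E)-2,4,7-trimethyl-8-(4-methylpent-3-en-1-yl)deca-1,7,9-trien-3-ol (C3 epimers)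
Conditions: THF, −78 °C; then H2O
Reagents that add atoms: none
Why: 1,2-Addition of the alkenyl Grignard reagent to the aldehyde brings in C8, C8a and its methyl; the carbinol configuration does not matter because it is oxidised next.

Step 12
Reactants: 17 (4R,7E)-2,4,7-trimethyl-8-(4-methylpent-3-en-1-yl)deca-1,7,9-trien-3-ol
Product: 18 (4R,7E)-2,4,7-trimethyl-8-(4-methylpent-3-en-1-yl)deca-1,7,9-trien-3-one
Conditions: Dess–Martin periodinane, pyridine, CH2Cl2, 0 °C
Reagents that add atoms: none
Why: Oxidation of the allylic carbinol gives the isopropenyl ketone under cold, near-neutral conditions that should preserve the α-stereocentre; the trienone is taken on without storage.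

Step 13
Reactants: 18 (4R,7E)-2,4,7-trimethyl-8-(4-methylpent-3-en-1-yl)deca-1,7,9-trien-3-one
Product: 19 (2R,4aR,8aS)-2,4a,8a-trimethyl-5-(4-methylpent-3-en-1-yl)-3,4,4a,7,8,8a-hexahydronaphthalen-1(2H)-one
Conditions: Me2AlCl (1.1 equiv), CH2Cl2, −78 → −20 °C
Reagents that add atoms: none
Why: Me2AlCl binds the ketone oxygen of the in-tether enone, and the diene (C4a=C5–C6=C7 in product locants) adds across the isopropenyl C8a=C8 bond in a type 1 intramolecular [4+2] cycloaddition; the closest known reaction type is the Lewis-acid-promoted cyclisation of 1,7,9-decatrien-3-ones. Bond formation should be asynchronous: the two unhindered CH2 termini (C7 and C8) bond first, and the tertiary allyl cation/aluminium enolate character that develops then collapses to join the two fully substituted carbons, so the congested C4a–C8a bond is made last and within a six-membered ring. Ring B is the cyclohexene formed by the cycloaddition itself, with its double bond left at C5=C6 and the side chain already on C5; ring A closes as the six-membered tether ring through the same C4a–C8a bond. The relation of C4a to C8a is set by the endo position of the complexed carbonyl under the diene, which, with the tether on the outside of the diene terminus, gives the cis fusion with both methyl groups on one face. Their absolute sense is set by C2: in the chair-like tether its methyl group is equatorial only on the diene face that puts it trans to the axial C8a methyl, whereas the other face forces a syn-axial methyl/methyl contact. The step needs endo over exo selectivity (cis versus trans fusion), which rests on Lewis acid complexation of the internal carbonyl, and it needs the α-stereocentre to survive, which rests on the low temperature and the non-protic, proton-scavenging alkylaluminium.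

Step 14
Reactants: 19 (2R,4aR,8aS)-2,4a,8a-trimethyl-5-(4-methylpent-3-en-1-yl)-3,4,4a,7,8,8a-hexahydronaphthalen-1(2H)-one
Product: 20 (2R,4aR,8aR)-2,4a,8a-trimethyl-1-methylidene-5-(4-methylpent-3-en-1-yl)-1,2,3,4,4a,7,8,8a-octahydronaphthalene
Conditions: Zn, CH2Br2, TiCl4, THF, 0 °C; then 19, CH2Cl2, rt
Reagents that add atoms: dibromomethane, BrCBr
Why: Lombardo–Takai methylenation (gem-dizinc reagent activated by TiCl4) is non-basic and suited to hindered, enolisable ketones, so C1 should gain its extra carbon without epimerisation at C2.

Step 15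
Reactants: 20 (2R,4aR,8aR)-2,4a,8a-trimethyl-1-methylidene-5-(4-methylpent-3-en-1-yl)-1,2,3,4,4a,7,8,8a-octahydronaphthalene
Product: 22 [(2R,4aR,8aR)-2,4a,8a-trimethyl-5-(4-methylpent-3-en-1-yl)-1,2,3,4,4a,7,8,8a-octahydronaphthalen-1-yl]methanol (C1 epimers), via B-alkyl-9-borabicyclononane 21 (not isolated)
Conditions: 9-BBN, THF, 0 °C → rt; then NaOH, H2O2, 0 °C
Reagents that add atoms: 9-borabicyclo[3.3.1]nonane, B1C2CCCC1CCC2 (boron in 21 only); hydrogen peroxide, OO
Why: Anti-Markovnikov hydroboration: 9-BBN places boron on the terminal carbon of a 1,1-disubstituted alkene far faster than it attacks trisubstituted alkenes, and oxidation gives the primary alcohol; the face of hydrogen delivery to C1 need not be controlled because step 16 equilibrates this centre.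

Step 16
Reactants: 22 [(2R,4aR,8aR)-2,4a,8a-trimethyl-5-(4-methylpent-3-en-1-yl)-1,2,3,4,4a,7,8,8a-octahydronaphthalen-1-yl]methanol
Product: 24 (1S,2R,4aR,8aR)-2,4a,8a-trimethyl-5-(4-methylpent-3-en-1-yl)-1,2,3,4,4a,7,8,8a-octahydronaphthalene-1-carbaldehyde, via C1-epimeric aldehyde mixture 23 (not isolated)
Conditions: Dess–Martin periodinane, pyridine, CH2Cl2, 0 °C; then DBU (cat.), CH2Cl2, rt
Reagents that add atoms: none
Why: Oxidation followed by base-mediated enolisation equilibrates C1; with C2, C4a and C8a fixed, the (1S) aldehyde has the formyl and C2 methyl groups both equatorial, whereas its epimer has the formyl group syn-axial to the C4a–C5 bond, so both hydroboration epimers should converge on 24.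

Step 17
Reactants: 24 (1S,2R,4aR,8aR)-2,4a,8a-trimethyl-5-(4-methylpent-3-en-1-yl)-1,2,3,4,4a,7,8,8a-octahydronaphthalene-1-carbaldehyde
Product: 25 (1S,2R,4aR,8aR)-2,4a,8a-trimethyl-5-(4-methylpent-3-en-1-yl)-1,2,3,4,4a,7,8,8a-octahydronaphthalene-1-carboxylic acid
Conditions: NaClO2, NaH2PO4, 2-methylbut-2-ene, t-BuOH/H2O, 0 °C → rt
Reagents that add atoms: sodium chlorite, [Na+].[O-]Cl=O
Why: Pinnick oxidation converts the aldehyde to the acid at mildly acidic pH without epimerisation, and the alkene scavenger protects the two trisubstituted double bonds from hypochlorous acid.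

Step 18
Reactants: 26 (S)-glycidol
Product: 27 (R)-glycidyl acetate [(2R)-oxiran-2-ylmethyl acetate]
Conditions: Ac2O, Et3N, DMAP (cat.), CH2Cl2, 0 °C
Reagents that add atoms: acetic anhydride, CC(=O)OC(C)=O
Why: Acetylation of the primary alcohol; the epoxide and its stereocentre are untouched, and the descriptor changes from S to R only through the priority rules.

Step 19
Reactants: 25 (1S,2R,4aR,8aR)-2,4a,8a-trimethyl-5-(4-methylpent-3-en-1-yl)-1,2,3,4,4a,7,8,8a-octahydronaphthalene-1-carboxylic acid; 27 (R)-glycidyl acetate
Product: 28 (2S)-3-(acetyloxy)-2-hydroxypropyl (1S,2R,4aR,8aR)-2,4a,8a-trimethyl-5-(4-methylpent-3-en-1-yl)-1,2,3,4,4a,7,8,8a-octahydronaphthalene-1-carboxylate (CNP0146255.1)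
Conditions: Et4NBr (10 mol %), toluene, 80 °C
Reagents that add atoms: none
Why: Halide-catalysed addition of a carboxylic acid to a glycidyl ester: the carboxylate attacks the terminal epoxide carbon (SN2), so the ester is made at oxygen, away from the hindered carbonyl, the glycerol stereocentre is untouched and the free 2-hydroxyl appears without protecting groups; the medium stays weakly acidic, which should suppress acyl migration.

## Compound list

1 | (S)-3-bromo-2-methylpropan-1-ol | OC[C@H](C)CBr | starting material
2 | (S)-(3-bromo-2-methylpropoxy)(tert-butyl)dimethylsilane | CC(C)(C)[Si](C)(C)OC[C@H](C)CBr | intermediate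
3 | methyl acetoacetate | COC(=O)CC(C)=O | starting material
4 | methyl acetoacetate dianion (sodium lithium salt) | C=C([O-])C=C([O-])OC.[Na+].[Li+] | intermediate (not isolated)
5 | methyl (6R)-7-[(tert-butyldimethylsilyl)oxy]-6-methyl-3-oxoheptanoate | COC(=O)CC(=O)CC[C@@H](C)CO[Si](C)(C)C(C)(C)C | intermediate
6 | 5-bromo-2-methylpent-2-ene | CC(C)=CCCBr | starting material
7 | methyl (6R)-7-[(tert-butyldimethylsilyl)oxy]-6-methyl-2-(4-methylpent-3-en-1-yl)-3-oxoheptanoate (C2 epimers) | COC(=O)C(CCC=C(C)C)C(=O)CC[C@@H](C)CO[Si](C)(C)C(C)(C)C | intermediate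
8 | sodium (Z)-enolate chelate of 7 | COC(=O)/C(CCC=C(C)C)=C(\[O-])CC[C@@H](C)CO[Si](C)(C)C(C)(C)C.[Na+] | intermediate (not isolated)
9 | methyl (2Z,6R)-7-[(tert-butyldimethylsilyl)oxy]-6-methyl-2-(4-methylpent-3-en-1-yl)-3-{[(trifluoromethyl)sulfonyl]oxy}hept-2-enoate | COC(=O)/C(CCC=C(C)C)=C(\OS(=O)(=O)C(F)(F)F)CC[C@@H](C)CO[Si](C)(C)C(C)(C)C | intermediate
10 | methyl (2E,6R)-7-[(tert-butyldimethylsilyl)oxy]-3,6-dimethyl-2-(4-methylpent-3-en-1-yl)hept-2-enoate | COC(=O)/C(CCC=C(C)C)=C(\C)CC[C@@H](C)CO[Si](C)(C)C(C)(C)C | intermediate
11 | (2E,6R)-7-[(tert-butyldimethylsilyl)oxy]-3,6-dimethyl-2-(4-methylpent-3-en-1-yl)hept-2-en-1-ol | OC/C(CCC=C(C)C)=C(\C)CC[C@@H](C)CO[Si](C)(C)C(C)(C)C | intermediate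
12 | (2E,6R)-7-[(tert-butyldimethylsilyl)oxy]-3,6-dimethyl-2-(4-methylpent-3-en-1-yl)hept-2-enal | O=C/C(CCC=C(C)C)=C(\C)CC[C@@H](C)CO[Si](C)(C)C(C)(C)C | intermediate
13 | tert-butyl{[(2R,5E)-2,5-dimethyl-6-(4-methylpent-3-en-1-yl)octa-5,7-dien-1-yl]oxy}dimethylsilane | C=C/C(CCC=C(C)C)=C(\C)CC[C@@H](C)CO[Si](C)(C)C(C)(C)C | intermediate
14 | (2R,5E)-2,5-dimethyl-6-(4-methylpent-3-en-1-yl)octa-5,7-dien-1-ol | C=C/C(CCC=C(C)C)=C(\C)CC[C@@H](C)CO | intermediate
15 | (2R,5E)-2,5-dimethyl-6-(4-methylpent-3-en-1-yl)octa-5,7-dienal | C=C/C(CCC=C(C)C)=C(\C)CC[C@@H](C)C=O | intermediate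
16 | isopropenylmagnesium bromide | CC(=C)[Mg]Br | starting material
17 | (4R,7E)-2,4,7-trimethyl-8-(4-methylpent-3-en-1-yl)deca-1,7,9-trien-3-ol (C3 epimers) | C=C/C(CCC=C(C)C)=C(\C)CC[C@@H](C)C(O)C(C)=C | intermediate
18 | (4R,7E)-2,4,7-trimethyl-8-(4-methylpent-3-en-1-yl)deca-1,7,9-trien-3-one | C=C/C(CCC=C(C)C)=C(\C)CC[C@@H](C)C(=O)C(C)=C | intermediate
19 | (2R,4aR,8aS)-2,4a,8a-trimethyl-5-(4-methylpent-3-en-1-yl)-3,4,4a,7,8,8a-hexahydronaphthalen-1(2H)-one | O=C1[C@H](C)CC[C@]2(C)C(CCC=C(C)C)=CCC[C@]12C | intermediate
20 | (2R,4aR,8aR)-2,4a,8a-trimethyl-1-methylidene-5-(4-methylpent-3-en-1-yl)-1,2,3,4,4a,7,8,8a-octahydronaphthalene | C=C1[C@H](C)CC[C@]2(C)C(CCC=C(C)C)=CCC[C@]12C | intermediate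
21 | 9-{[(2R,4aR,8aR)-2,4a,8a-trimethyl-5-(4-methylpent-3-en-1-yl)-1,2,3,4,4a,7,8,8a-octahydronaphthalen-1-yl]methyl}-9-borabicyclo[3.3.1]nonane (C1 epimers) | C(B1C2CCCC1CCC2)C1[C@H](C)CC[C@]2(C)C(CCC=C(C)C)=CCC[C@]12C | intermediate (not isolated)
22 | [(2R,4aR,8aR)-2,4a,8a-trimethyl-5-(4-methylpent-3-en-1-yl)-1,2,3,4,4a,7,8,8a-octahydronaphthalen-1-yl]methanol (C1 epimers) | OCC1[C@H](C)CC[C@]2(C)C(CCC=C(C)C)=CCC[C@]12C | intermediate
23 | (2R,4aR,8aR)-2,4a,8a-trimethyl-5-(4-methylpent-3-en-1-yl)-1,2,3,4,4a,7,8,8a-octahydronaphthalene-1-carbaldehyde (C1 epimers) | O=CC1[C@H](C)CC[C@]2(C)C(CCC=C(C)C)=CCC[C@]12C | intermediate (not isolated)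
24 | (1S,2R,4aR,8aR)-2,4a,8a-trimethyl-5-(4-methylpent-3-en-1-yl)-1,2,3,4,4a,7,8,8a-octahydronaphthalene-1-carbaldehyde | O=C[C@H]1[C@H](C)CC[C@]2(C)C(CCC=C(C)C)=CCC[C@]12C | intermediate
25 | (1S,2R,4aR,8aR)-2,4a,8a-trimethyl-5-(4-methylpent-3-en-1-yl)-1,2,3,4,4a,7,8,8a-octahydronaphthalene-1-carboxylic acid | OC(=O)[C@H]1[C@H](C)CC[C@]2(C)C(CCC=C(C)C)=CCC[C@]12C | intermediate
26 | (S)-glycidol | OC[C@H]1CO1 | starting material
27 | (R)-glycidyl acetate | CC(=O)OC[C@H]1CO1 | intermediate
28 | (2S)-3-(acetyloxy)-2-hydroxypropyl (1S,2R,4aR,8aR)-2,4a,8a-trimethyl-5-(4-methylpent-3-en-1-yl)-1,2,3,4,4a,7,8,8a-octahydronaphthalene-1-carboxylate | CC(=O)OC[C@H](O)COC(=O)[C@H]1[C@H](C)CC[C@]2(C)C(CCC=C(C)C)=CCC[C@]12C | target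

## Step count and least certain steps

Total: 19 steps. Longest linear sequence: 18 steps (steps 1–17 and 19, from 1); step 18 is a one-step side branch.

**Step 13 (key step).** The most likely failure is closure through the exo arrangement, which gives the trans-fused isomer, or proton loss from the polarised intermediate before the second bond forms (an ene-type diversion). Both are plausible because that bond joins two fully substituted carbons and the diene terminus carries an inside methyl group. Fallback, setting out from 18: treatment with 1,2-bis(trimethylsilyloxy)ethane and TMSOTf at −78 °C should give, by silyl-transfer ketalisation, 2-[(2R,5E)-5-methyl-6-(4-methylpent-3-en-1-yl)octa-5,7-dien-2-yl]-2-(prop-1-en-2-yl)-1,3-dioxolane F1. The same acid ionises it to a 2-alkoxyallyl cation, a much stronger dienophile (ionic Diels–Alder reaction of enone acetals), while the chair-like tether and the C2 relay stay the same. Cyclisation gives the ethylene ketal of the bicyclic ketone F2, and pyridinium tosylate in wet acetone returns the route to 19.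

**Step 14.** Methylenation may stall because the carbonyl is shielded by the C8a quaternary centre and the C2 methyl group, so that reagent decomposition outruns addition. Fallback, setting out from 19: Corey–Chaykovsky epoxidation with the smaller dimethylsulfonium methylide (Me3SI, n-BuLi, THF, −10 °C) gives the spiro-epoxide at C1 F3. BF3·OEt2 at −78 °C opens it at the tertiary carbon, and a 1,2-hydride shift (Meinwald rearrangement) gives the aldehyde mixture 23, which rejoins the route at the equilibration of step 16.

**Step 15.** Chemoselectivity may be lost: the side-chain trisubstituted alkene may be hydroborated competitively because the exocyclic methylene lies between a quaternary and a tertiary carbon. Fallback, setting out from 19, so that no alkene has to be distinguished: lithiated (methoxymethyl)trimethylsilane (s-BuLi, THF, −78 °C) adds to the ketone to give the 1-[methoxy(trimethylsilyl)methyl] tertiary alcohol F4. KH induces Peterson elimination to the 1-(methoxymethylidene) enol ether F5, and aqueous oxalic acid hydrolyses this to the aldehyde mixture 23, which rejoins the route at the equilibration of step 16.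

**Step 19.** Acyl migration to the 2-position, attack at the internal epoxide carbon, or slow addition of the hindered carboxylate at 80 °C may give isomeric glycerides. Fallback, setting out from 25: Cs2CO3 in DMF and commercial [(4S)-2,2-dimethyl-1,3-dioxolan-4-yl]methyl 4-methylbenzenesulfonate alkylate the carboxylate at oxygen to give the [(4S)-2,2-dimethyl-1,3-dioxolan-4-yl]methyl ester F6. Aqueous acetic acid at rt removes the acetonide to give the (2S)-2,3-dihydroxypropyl ester F7, and lipase-catalysed acetylation of the primary hydroxyl (Candida antarctica lipase B, vinyl acetate, t-BuOMe) returns the route to 28.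

## Further compounds

F1 | step 13 | 2-[(2R,5E)-5-methyl-6-(4-methylpent-3-en-1-yl)octa-5,7-dien-2-yl]-2-(prop-1-en-2-yl)-1,3-dioxolane | C=C/C(CCC=C(C)C)=C(\C)CC[C@@H](C)C1(OCCO1)C(C)=C
F2 | step 13 | ethylene ketal of ketone 19 (spiro-1,3-dioxolane at C1) | O1CCOC12[C@H](C)CC[C@]3(C)C(CCC=C(C)C)=CCC[C@]23C
F3 | step 14 | spiro-epoxide of 19 at C1 (spiro carbon not controlled) | C1OC12[C@H](C)CC[C@]3(C)C(CCC=C(C)C)=CCC[C@]23C
F4 | step 15 | (2R,4aR,8aS)-1-[methoxy(trimethylsilyl)methyl]-2,4a,8a-trimethyl-5-(4-methylpent-3-en-1-yl)-1,2,3,4,4a,7,8,8a-octahydronaphthalen-1-ol (new centres not controlled) | COC([Si](C)(C)C)C1(O)[C@H](C)CC[C@]2(C)C(CCC=C(C)C)=CCC[C@]12C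
F5 | step 15 | (2R,4aR,8aS)-1-(methoxymethylidene)-2,4a,8a-trimethyl-5-(4-methylpent-3-en-1-yl)-1,2,3,4,4a,7,8,8a-octahydronaphthalene | COC=C1[C@H](C)CC[C@]2(C)C(CCC=C(C)C)=CCC[C@]12C
F6 | step 19 | [(4S)-2,2-dimethyl-1,3-dioxolan-4-yl]methyl ester of acid 25 | CC1(C)OC[C@@H](COC(=O)[C@H]2[C@H](C)CC[C@]3(C)C(CCC=C(C)C)=CCC[C@]23C)O1
F7 | step 19 | (2S)-2,3-dihydroxypropyl ester of acid 25 | OC[C@H](O)COC(=O)[C@H]1[C@H](C)CC[C@]2(C)C(CCC=C(C)C)=CCC[C@]12C
A1 | alternative 1 | 2,3-dimethylcyclohex-2-en-1-one | CC1=C(C)C(=O)CCC1
A2 | alternative 1 | methyl (2E)-3-methylpenta-2,4-dienoate | COC(=O)/C=C(\C)C=C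
A3 | alternative 1 | methyl 2,4a,8a-trimethyl-5-oxo-1,4,4a,5,6,7,8,8a-octahydronaphthalene-1-carboxylate (cis-fused; ester cis to both angular methyls; enantiomer matching the target) | COC(=O)[C@H]1C(C)=CC[C@]2(C)C(=O)CCC[C@]12C
A4 | alternative 2 | methyl (2E,8E,10E)-3,8-dimethyl-7-oxododeca-2,8,10-trienoate | COC(=O)/C=C(\C)CCCC(=O)/C(C)=C/C=C/C
A5 | alternative 2 | methyl 2,4a,8a-trimethyl-5-oxo-1,2,4a,5,6,7,8,8a-octahydronaphthalene-1-carboxylate (cis-fused; configuration matching the target) | COC(=O)[C@H]1[C@H](C)C=C[C@]2(C)C(=O)CCC[C@]12C
A6 | alternative 3 | methyl (3R)-3-methyl-5-(2-methyl-6-oxocyclohex-1-en-1-yl)pentanoate | COC(=O)C[C@H](C)CCC1=C(C)CCCC1=O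
A7 | alternative 3 | methyl (1S,2R,4aS,8aR)-2,4a,8a-trimethyl-5-oxodecahydronaphthalene-1-carboxylate | COC(=O)[C@H]1[C@H](C)CC[C@]2(C)C(=O)CCC[C@]12C
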